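**Retrosynthetic overview**

- The strategy rests on ring C: it is fused to ring D at C3a'–C7a', carries oxygen on C7a' (O1') and C6' and the C3 carbon on C4'. It therefore maps onto one 1,6-diyne (an ynol ether tethered through O1'–C2'–C3') plus an alkoxyacetylene.
- Target ⇐ ether cleavage, acetal hydrolysis and C2 epimerisation ⇐ ring B closed last at C2–C3 by rhodium-carbene C–H insertion of a diaryl diazomethane, itself made from a C4' aldehyde and a ring A aryllithium.
- C4' aldehyde ⇐ [2+2+2] of the anti ethynyl ether diyne with ethoxyacetylene, closing rings D and C together (C3a'–C7a', C4'–C5', C6'–C7'). The alkyne terminus carries C3 itself as CH2OTBS, because a silyl or halogen placeholder on C4' (meta to both oxygens) could not be exchanged selectively next to the activated C–H positions of rings C, E and G'.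
- Diyne ⇐ anti homopropargylic alcohol (C2'/C3') ⇐ allenylzinc from an enantioenriched propargylic phosphate plus 4-methoxybenzaldehyde ⇐ asymmetric alkynylation of 3,5-dimethoxybenzaldehyde.
- Ring order: D and C together (step 6), ring A attached (step 11), ring B (step 14).

Key step: step 6

Assumption: the (R,R)-ProPhenol–zinc catalyst is taken to add the alkynyl group to the Re face of 3,5-dimethoxybenzaldehyde, and Rh2(R-PTAD)4 to give the 3R sense of C–H insertion; if either sense is the opposite, the mirror-image ligand or catalyst is used with no other change.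

**Route**

Step 1
Reactants: 1 3,5-dimethoxybenzaldehyde; 2 tert-butyldimethyl(prop-2-yn-1-yloxy)silane
Product: 3 (1S)-4-[(tert-butyldimethylsilyl)oxy]-1-(3,5-dimethoxyphenyl)but-2-yn-1-ol
Conditions: Me2Zn, (R,R)-ProPhenol (cat.), Ph3P=O (cat.), toluene, 0 °C
Reagents that add atoms: none
Why: Zinc–ProPhenol asymmetric alkynylation of an aryl aldehyde, in which the dinuclear zinc catalyst holds aldehyde and alkynylzinc together and delivers the alkynyl group to the Re face, setting the carbinol centre as S.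

Step 2
Reactants: 3 (1S)-4-[(tert-butyldimethylsilyl)oxy]-1-(3,5-dimethoxyphenyl)but-2-yn-1-ol
Product: 4 (1S)-4-[(tert-butyldimethylsilyl)oxy]-1-(3,5-dimethoxyphenyl)but-2-yn-1-yl diethyl phosphate
Conditions: ClP(O)(OEt)2, Et3N, DMAP (cat.), CH2Cl2, 0 °C
Reagents that add atoms: diethyl chlorophosphate, CCOP(=O)(Cl)OCC
Why: O-phosphorylation of a secondary alcohol leaves the C–O bond and hence the S centre untouched and gives a leaving group that can be isolated, which the corresponding benzylic mesylate could not.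

Step 3
Reactants: 4 (1S)-4-[(tert-butyldimethylsilyl)oxy]-1-(3,5-dimethoxyphenyl)but-2-yn-1-yl diethyl phosphate; 5 4-methoxybenzaldehyde
Product: 7 (1R,2R)-5-[(tert-butyldimethylsilyl)oxy]-2-(3,5-dimethoxyphenyl)-1-(4-methoxyphenyl)pent-3-yn-1-ol, via allenylzinc 6 (not isolated)
Conditions: Pd(OAc)2 (5 mol%), PPh3 (5 mol%), Et2Zn (3 equiv), THF, −20 °C
Reagents that add atoms: none
Why: Marshall propargylation, in which zerovalent palladium displaces the phosphate anti (SN2') to an allenylpalladium, transmetalation to zinc keeps the axis, and SE2' addition to the aldehyde through a closed six-membered transition state inverts the former phosphate carbon overall (2R) and places the new hydroxyl anti to the 3,5-dimethoxyphenyl group (1R).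

Step 4
Reactants: 7 (1R,2R)-5-[(tert-butyldimethylsilyl)oxy]-2-(3,5-dimethoxyphenyl)-1-(4-methoxyphenyl)pent-3-yn-1-ol; 8 trichloroethylene
Product: 10 tert-butyl{[(4R,5R)-5-{[(E)-1,2-dichloroethenyl]oxy}-4-(3,5-dimethoxyphenyl)-5-(4-methoxyphenyl)pent-2-yn-1-yl]oxy}dimethylsilane, via dichloroacetylene 9 (not isolated)
Conditions: KH, THF, 0 °C; Cl2C=CHCl, −50 °C → rt
Reagents that add atoms: none
Why: First half of the dichlorovinyl ether route to ynol ethers, in which KH turns trichloroethylene into dichloroacetylene and the potassium alkoxide adds to it anti to give the E dichlorovinyl ether without touching either stereocentre.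

Step 5
Reactants: 10 tert-butyl{[(4R,5R)-5-{[(E)-1,2-dichloroethenyl]oxy}-4-(3,5-dimethoxyphenyl)-5-(4-methoxyphenyl)pent-2-yn-1-yl]oxy}dimethylsilane
Product: 13 tert-butyl{[(4R,5R)-4-(3,5-dimethoxyphenyl)-5-(ethynyloxy)-5-(4-methoxyphenyl)pent-2-yn-1-yl]oxy}dimethylsilane, via chloroethynyl ether 11 (not isolated), via lithium acetylide 12 (not isolated)
Conditions: n-BuLi (2.2 equiv), THF, −78 → −40 °C; then H2O/THF, −78 → 0 °C
Reagents that add atoms: none
Why: Second half of the same route (dehydrochlorination, then chlorine–lithium exchange and protonation), in which n-BuLi removes the vinyl proton, loss of LiCl gives the chloroalkyne and exchange gives the lithium acetylide, while at −78 °C the C3' methine and the silyl ether should be left alone.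

Step 6
Reactants: 13 tert-butyl{[(4R,5R)-4-(3,5-dimethoxyphenyl)-5-(ethynyloxy)-5-(4-methoxyphenyl)pent-2-yn-1-yl]oxy}dimethylsilane; 14 ethoxyacetylene
Product: 15 tert-butyl{[(2R,3R)-3-(3,5-dimethoxyphenyl)-6-ethoxy-2-(4-methoxyphenyl)-2,3-dihydro-1-benzofuran-4-yl]methoxy}dimethylsilane
Conditions: [Rh(cod)2]BF4 (5 mol%), rac-BINAP (5 mol%), H2 then Ar, CH2Cl2, rt; slow addition of 13 to 14 (4 equiv)
Reagents that add atoms: none
Why: Proposed new method: the cationic monovalent rhodium–BINAP fragment should couple the two alkyne units of 13 oxidatively to a bicyclic rhodacyclopentadiene, a five-membered closure that forms C3a'–C7a' and ring D through the O1'–C2'–C3' tether. Ethoxyacetylene then inserts and reductive elimination forms C6'–C7' and C4'–C5', closing ring C as the new benzene ring. The closest known reaction type is the rhodium-catalysed [2+2+2] cycloaddition of 1,6-diynes with terminal alkynes, including nitrogen-tethered ynamide diynes that give indolines; an alkyl ynol ether as tether combined with an alkoxyacetylene as partner has not been shown. The step needs one orientation of ethoxyacetylene: the electron-rich unsubstituted terminus C7' should bond to the electrophilic oxygen-bearing carbon of ethoxyacetylene, and the CH2OTBS-substituted terminus C4' to its unsubstituted CH, so that polarity and steric demand both put OEt on C6'. No stereocentre is formed, and C2' and C3' are carried unchanged because nothing in the neutral, room-temperature medium ionises the benzylic C2'–O bond. Cross-reaction over homo-trimerisation of 14 and over thermal rearrangement of the benzylic ynol ether is secured by slow addition of 13 to excess 14 at room temperature.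

Step 7
Reactants: 15 tert-butyl{[(2R,3R)-3-(3,5-dimethoxyphenyl)-6-ethoxy-2-(4-methoxyphenyl)-2,3-dihydro-1-benzofuran-4-yl]methoxy}dimethylsilane
Product: 16 [(2R,3R)-3-(3,5-dimethoxyphenyl)-6-ethoxy-2-(4-methoxyphenyl)-2,3-dihydro-1-benzofuran-4-yl]methanol
Conditions: TBAF, THF, 0 °C
Reagents that add atoms: none
Why: Fluoride cleavage of a primary silyl ether (desilylation), to which the aryl ethers and the dihydrobenzofuran are inert.

Step 8
Reactants: 16 [(2R,3R)-3-(3,5-dimethoxyphenyl)-6-ethoxy-2-(4-methoxyphenyl)-2,3-dihydro-1-benzofuran-4-yl]methanol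
Product: 17 (2R,3R)-3-(3,5-dimethoxyphenyl)-6-ethoxy-2-(4-methoxyphenyl)-2,3-dihydro-1-benzofuran-4-carbaldehyde
Conditions: MnO2, CH2Cl2, rt
Reagents that add atoms: none
Why: MnO2 oxidation of a benzylic alcohol stops at the aldehyde and is neutral, so the acid-sensitive C2'–O bond is not disturbed.

Step 9
Reactants: 18 3-bromo-4-hydroxybenzaldehyde; 19 4-methoxybenzyl chloride
Product: 20 3-bromo-4-[(4-methoxyphenyl)methoxy]benzaldehyde
Conditions: K2CO3, DMF, rt
Reagents that add atoms: none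
Why: Williamson ether synthesis on an acidic phenol, which installs on the ring A oxygen the CH2Ar group that will become C2 with ring G.

Step 10
Reactants: 20 3-bromo-4-[(4-methoxyphenyl)methoxy]benzaldehyde
Product: 21 2-{3-bromo-4-[(4-methoxyphenyl)methoxy]phenyl}-1,3-dioxolane
Conditions: ethylene glycol, PPTS (cat.), toluene, reflux (Dean–Stark)
Reagents that add atoms: ethylene glycol, OCCO
Why: Acetalisation under mild acid with removal of water masks the future C5 aldehyde against the aryllithium and hydrazine steps while the benzylic aryl ether survives.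

Step 11
Reactants: 21 2-{3-bromo-4-[(4-methoxyphenyl)methoxy]phenyl}-1,3-dioxolane; 17 (2R,3R)-3-(3,5-dimethoxyphenyl)-6-ethoxy-2-(4-methoxyphenyl)-2,3-dihydro-1-benzofuran-4-carbaldehyde
Product: 23 {5-(1,3-dioxolan-2-yl)-2-[(4-methoxyphenyl)methoxy]phenyl}[(2R,3R)-3-(3,5-dimethoxyphenyl)-6-ethoxy-2-(4-methoxyphenyl)-2,3-dihydro-1-benzofuran-4-yl]methanol (both carbinol epimers), via aryllithium 22 (not isolated)
Conditions: 21, n-BuLi, THF, −78 °C; then 17, −78 °C
Reagents that add atoms: none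
Why: Bromine–lithium exchange ortho to the ether followed by 1,2-addition to the non-enolisable aldehyde forms the C3–C3a bond; the new carbinol centre is not controlled and is removed in the next step.

Step 12
Reactants: 23 {5-(1,3-dioxolan-2-yl)-2-[(4-methoxyphenyl)methoxy]phenyl}[(2R,3R)-3-(3,5-dimethoxyphenyl)-6-ethoxy-2-(4-methoxyphenyl)-2,3-dihydro-1-benzofuran-4-yl]methanol
Product: 24 {5-(1,3-dioxolan-2-yl)-2-[(4-methoxyphenyl)methoxy]phenyl}[(2R,3R)-3-(3,5-dimethoxyphenyl)-6-ethoxy-2-(4-methoxyphenyl)-2,3-dihydro-1-benzofuran-4-yl]methanone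
Conditions: Dess–Martin periodinane, NaHCO3, CH2Cl2, rt
Reagents that add atoms: none
Why: Dess–Martin oxidation of a hindered diaryl carbinol to the ketone under buffered conditions that spare the acetal and the benzylic ethers.

Step 13
Reactants: 24 {5-(1,3-dioxolan-2-yl)-2-[(4-methoxyphenyl)methoxy]phenyl}[(2R,3R)-3-(3,5-dimethoxyphenyl)-6-ethoxy-2-(4-methoxyphenyl)-2,3-dihydro-1-benzofuran-4-yl]methanone
Product: 25 hydrazone of 24 at the diaryl ketone carbon
Conditions: N2H4·H2O, EtOH, 90 °C (sealed tube)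
Reagents that add atoms: hydrazine, NN
Why: Condensation of the diaryl ketone with excess hydrazine (hydrazone formation) is run without acid, so the dioxolane is kept.

Step 14
Reactants: 25 hydrazone of 24
Product: 27 2-[(2S,3R)-3-[(2R,3R)-3-(3,5-dimethoxyphenyl)-6-ethoxy-2-(4-methoxyphenyl)-2,3-dihydro-1-benzofuran-4-yl]-2-(4-methoxyphenyl)-2,3-dihydro-1-benzofuran-5-yl]-1,3-dioxolane (ring B cis), via diazo compound 26 (not isolated)
Conditions: MnO2, CH2Cl2, 0 °C; filter; Rh2(R-PTAD)4 (1 mol%), CH2Cl2, 0 °C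
Reagents that add atoms: none
Why: Rh2(R-PTAD)4 turns diazo compound 26 into a donor/donor rhodium carbene that inserts into the benzylic C–H bond of the ortho OCH2Ar ether five atoms away (intramolecular carbene C–H insertion), closing ring B at C2–C3 cis, with the chiral carboxylate ligands choosing the carbene face so that C3 is R (and C2 S for the moment).

Step 15
Reactants: 27 ring B cis acetal
Product: 29 (2R,3R)-3-[(2R,3R)-3-(3,5-dimethoxyphenyl)-6-ethoxy-2-(4-methoxyphenyl)-2,3-dihydro-1-benzofuran-4-yl]-2-(4-methoxyphenyl)-2,3-dihydro-1-benzofuran-5-carbaldehyde, via trans acetal 28 (not isolated)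
Conditions: TFA, CH2Cl2, 0 °C; then H2O, rt
Reagents that add atoms: water, O
Why: Acid-mediated epimerisation followed by acetal hydrolysis, in which TFA reversibly ionises the C2–O1 bond to a cation stabilised by the 4-methoxyphenyl group and the ring A phenol closes again to the more stable trans ring B (C2 becomes R while C3 and the already trans ring D keep their configuration), after which water frees the aldehyde.

Step 16
Reactants: 29 trans pentaether aldehyde
Product: 30 (2R,3R)-3-[(2R,3R)-3-(3,5-dihydroxyphenyl)-6-hydroxy-2-(4-hydroxyphenyl)-2,3-dihydro-1-benzofuran-4-yl]-2-(4-hydroxyphenyl)-2,3-dihydro-1-benzofuran-5-carbaldehyde (CNP0318276.1)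
Conditions: BBr3, CH2Cl2, −78 °C → rt; then H2O
Reagents that add atoms: none
Why: Lewis-acid ether cleavage, in which BBr3 removes the four aryl methyl ethers and the aryl ethyl ether by bromide attack on the boron-complexed alkyl groups, the aldehyde returning on aqueous work-up and both trans rings being the thermodynamic isomers should any C2–O ionisation occur.

**Compound list**

1 | 3,5-dimethoxybenzaldehyde | COc1cc(C=O)cc(OC)c1 | starting material
2 | tert-butyldimethyl(prop-2-yn-1-yloxy)silane | C#CCO[Si](C)(C)C(C)(C)C | starting material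
3 | (1S)-4-[(tert-butyldimethylsilyl)oxy]-1-(3,5-dimethoxyphenyl)but-2-yn-1-ol | CC(C)(C)[Si](C)(C)OCC#C[C@H](c1cc(OC)cc(OC)c1)O | intermediate
4 | (1S)-4-[(tert-butyldimethylsilyl)oxy]-1-(3,5-dimethoxyphenyl)but-2-yn-1-yl diethyl phosphate | CC(C)(C)[Si](C)(C)OCC#C[C@H](c1cc(OC)cc(OC)c1)OP(=O)(OCC)OCC | intermediate
5 | 4-methoxybenzaldehyde | COc1ccc(C=O)cc1 | starting material
6 | ethyl{(aR)-1-[(tert-butyldimethylsilyl)oxy]-4-(3,5-dimethoxyphenyl)buta-2,3-dien-2-yl}zinc | CC[Zn]C(CO[Si](C)(C)C(C)(C)C)=[C@]=C([H])c1cc(OC)cc(OC)c1 | intermediate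
7 | (1R,2R)-5-[(tert-butyldimethylsilyl)oxy]-2-(3,5-dimethoxyphenyl)-1-(4-methoxyphenyl)pent-3-yn-1-ol | CC(C)(C)[Si](C)(C)OCC#C[C@@H](c1cc(OC)cc(OC)c1)[C@H](c1ccc(OC)cc1)O | intermediate
8 | trichloroethylene | ClC=C(Cl)Cl | starting material
9 | dichloroacetylene | ClC#CCl | intermediate
10 | tert-butyl{[(4R,5R)-5-{[(E)-1,2-dichloroethenyl]oxy}-4-(3,5-dimethoxyphenyl)-5-(4-methoxyphenyl)pent-2-yn-1-yl]oxy}dimethylsilane | CC(C)(C)[Si](C)(C)OCC#C[C@@H](c1cc(OC)cc(OC)c1)[C@H](c1ccc(OC)cc1)O/C(Cl)=C\Cl | intermediate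
11 | tert-butyl{[(4R,5R)-5-[(chloroethynyl)oxy]-4-(3,5-dimethoxyphenyl)-5-(4-methoxyphenyl)pent-2-yn-1-yl]oxy}dimethylsilane | CC(C)(C)[Si](C)(C)OCC#C[C@@H](c1cc(OC)cc(OC)c1)[C@H](c1ccc(OC)cc1)OC#CCl | intermediate
12 | ({[(1R,2R)-5-[(tert-butyldimethylsilyl)oxy]-2-(3,5-dimethoxyphenyl)-1-(4-methoxyphenyl)pent-3-yn-1-yl]oxy}ethynyl)lithium | CC(C)(C)[Si](C)(C)OCC#C[C@@H](c1cc(OC)cc(OC)c1)[C@H](c1ccc(OC)cc1)OC#C[Li] | intermediate
13 | tert-butyl{[(4R,5R)-4-(3,5-dimethoxyphenyl)-5-(ethynyloxy)-5-(4-methoxyphenyl)pent-2-yn-1-yl]oxy}dimethylsilane | CC(C)(C)[Si](C)(C)OCC#C[C@@H](c1cc(OC)cc(OC)c1)[C@H](c1ccc(OC)cc1)OC#C | intermediate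
14 | ethoxyacetylene | CCOC#C | starting material
15 | tert-butyl{[(2R,3R)-3-(3,5-dimethoxyphenyl)-6-ethoxy-2-(4-methoxyphenyl)-2,3-dihydro-1-benzofuran-4-yl]methoxy}dimethylsilane | CC(C)(C)[Si](C)(C)OCc1cc(OCC)cc2c1[C@@H](c1cc(OC)cc(OC)c1)[C@H](c1ccc(OC)cc1)O2 | intermediate
16 | [(2R,3R)-3-(3,5-dimethoxyphenyl)-6-ethoxy-2-(4-methoxyphenyl)-2,3-dihydro-1-benzofuran-4-yl]methanol | OCc1cc(OCC)cc2c1[C@@H](c1cc(OC)cc(OC)c1)[C@H](c1ccc(OC)cc1)O2 | intermediate
17 | (2R,3R)-3-(3,5-dimethoxyphenyl)-6-ethoxy-2-(4-methoxyphenyl)-2,3-dihydro-1-benzofuran-4-carbaldehyde | O=Cc1cc(OCC)cc2c1[C@@H](c1cc(OC)cc(OC)c1)[C@H](c1ccc(OC)cc1)O2 | intermediate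
18 | 3-bromo-4-hydroxybenzaldehyde | O=Cc1ccc(O)c(Br)c1 | starting material
19 | 4-methoxybenzyl chloride | COc1ccc(CCl)cc1 | starting material
20 | 3-bromo-4-[(4-methoxyphenyl)methoxy]benzaldehyde | O=Cc1ccc(OCc2ccc(OC)cc2)c(Br)c1 | intermediate
21 | 2-{3-bromo-4-[(4-methoxyphenyl)methoxy]phenyl}-1,3-dioxolane | Brc1cc(C2OCCO2)ccc1OCc1ccc(OC)cc1 | intermediate
22 | {5-(1,3-dioxolan-2-yl)-2-[(4-methoxyphenyl)methoxy]phenyl}lithium | [Li]c1cc(C2OCCO2)ccc1OCc1ccc(OC)cc1 | intermediate
23 | {5-(1,3-dioxolan-2-yl)-2-[(4-methoxyphenyl)methoxy]phenyl}[(2R,3R)-3-(3,5-dimethoxyphenyl)-6-ethoxy-2-(4-methoxyphenyl)-2,3-dihydro-1-benzofuran-4-yl]methanol (both carbinol epimers) | OC(c1cc(C2OCCO2)ccc1OCc1ccc(OC)cc1)c1cc(OCC)cc2c1[C@@H](c1cc(OC)cc(OC)c1)[C@H](c1ccc(OC)cc1)O2 | intermediate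
24 | {5-(1,3-dioxolan-2-yl)-2-[(4-methoxyphenyl)methoxy]phenyl}[(2R,3R)-3-(3,5-dimethoxyphenyl)-6-ethoxy-2-(4-methoxyphenyl)-2,3-dihydro-1-benzofuran-4-yl]methanone | O=C(c1cc(C2OCCO2)ccc1OCc1ccc(OC)cc1)c1cc(OCC)cc2c1[C@@H](c1cc(OC)cc(OC)c1)[C@H](c1ccc(OC)cc1)O2 | intermediate
25 | hydrazone of ketone 24 | NN=C(c1cc(C2OCCO2)ccc1OCc1ccc(OC)cc1)c1cc(OCC)cc2c1[C@@H](c1cc(OC)cc(OC)c1)[C@H](c1ccc(OC)cc1)O2 | intermediate
26 | diaryl diazomethane from 25 | [N-]=[N+]=C(c1cc(C2OCCO2)ccc1OCc1ccc(OC)cc1)c1cc(OCC)cc2c1[C@@H](c1cc(OC)cc(OC)c1)[C@H](c1ccc(OC)cc1)O2 | intermediate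
27 | 2-[(2S,3R)-3-[(2R,3R)-3-(3,5-dimethoxyphenyl)-6-ethoxy-2-(4-methoxyphenyl)-2,3-dihydro-1-benzofuran-4-yl]-2-(4-methoxyphenyl)-2,3-dihydro-1-benzofuran-5-yl]-1,3-dioxolane (ring B cis) | O1CCOC1c1ccc2c(c1)[C@@H](c1cc(OCC)cc3c1[C@@H](c1cc(OC)cc(OC)c1)[C@H](c1ccc(OC)cc1)O3)[C@@H](c1ccc(OC)cc1)O2 | intermediate
28 | 2-[(2R,3R)-3-[(2R,3R)-3-(3,5-dimethoxyphenyl)-6-ethoxy-2-(4-methoxyphenyl)-2,3-dihydro-1-benzofuran-4-yl]-2-(4-methoxyphenyl)-2,3-dihydro-1-benzofuran-5-yl]-1,3-dioxolane (ring B trans) | O1CCOC1c1ccc2c(c1)[C@@H](c1cc(OCC)cc3c1[C@@H](c1cc(OC)cc(OC)c1)[C@H](c1ccc(OC)cc1)O3)[C@H](c1ccc(OC)cc1)O2 | intermediate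
29 | (2R,3R)-3-[(2R,3R)-3-(3,5-dimethoxyphenyl)-6-ethoxy-2-(4-methoxyphenyl)-2,3-dihydro-1-benzofuran-4-yl]-2-(4-methoxyphenyl)-2,3-dihydro-1-benzofuran-5-carbaldehyde | O=Cc1ccc2c(c1)[C@@H](c1cc(OCC)cc3c1[C@@H](c1cc(OC)cc(OC)c1)[C@H](c1ccc(OC)cc1)O3)[C@H](c1ccc(OC)cc1)O2 | intermediate
30 | (2R,3R)-3-[(2R,3R)-3-(3,5-dihydroxyphenyl)-6-hydroxy-2-(4-hydroxyphenyl)-2,3-dihydro-1-benzofuran-4-yl]-2-(4-hydroxyphenyl)-2,3-dihydro-1-benzofuran-5-carbaldehyde | O=Cc1ccc2c(c1)[C@@H](c1cc(O)cc3c1[C@@H](c1cc(O)cc(O)c1)[C@H](c1ccc(O)cc1)O3)[C@H](c1ccc(O)cc1)O2 | target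

**Step count and risks**

Total step count: 16. Longest linear sequence: 14 steps (steps 1–8 and 11–16; steps 9–10 make the ring A fragment).

Steps most likely to fail:

1. Step 6 (the labelled step). The diyne may be consumed by homo-trimerisation of ethoxyacetylene or dimerisation of the diyne, the benzylic ynol ether may rearrange or hydrate before it is engaged, or ethoxyacetylene may insert in the other orientation. The fallback uses known chemistry only, sets out from 1 and 19 and comes back at 17; it builds rings C and D without an ynol ether, by the carbene C–H insertion that closes ring B in the main route.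
   - Commercial 3,5-dihydroxybenzaldehyde is alkylated twice with 19 (K2CO3, DMF) to 3,5-bis[(4-methoxyphenyl)methoxy]benzaldehyde F1.
   - NBS in MeCN brominates the position between the formyl group and one ether to give 2-bromo-3,5-bis[(4-methoxyphenyl)methoxy]benzaldehyde F2.
   - Ethylene glycol and PPTS give 2-{2-bromo-3,5-bis[(4-methoxyphenyl)methoxy]phenyl}-1,3-dioxolane F3.
   - Bromine–lithium exchange (n-BuLi, THF, −78 °C) and addition to 1 give the diaryl carbinol F4, and Dess–Martin oxidation gives the diaryl ketone F5.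
   - Hydrazine gives the hydrazone F6; MnO2 gives the diazo compound F7.
   - Rh2(R-PTAD)4 closes ring D by insertion into the benzylic C–H bond of the ortho ether to give the cis dihydrobenzofuran acetal F8, with C3' set by the catalyst.
   - Aqueous TFA removes the remaining 4-methoxybenzyl ether and the acetal and turns C2' to trans, giving the phenol aldehyde F9; EtI and K2CO3 then give 17.

2. Step 3. The aryl-substituted allenylzinc may lose its axial configuration through the benzylic propargylzinc isomer before it adds, and an aromatic aldehyde may give incomplete anti selectivity, so both enantiomeric purity and the C2'/C3' relation are at risk. The fallback sets out from 3 and comes back at 7.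
   - ClCO2Me and pyridine give the methyl carbonate F10.
   - CuOtBu/Xantphos (monovalent copper) with B2pin2 effects anti SN2' borylation to the isolable, configurationally stable allenylboronate F11.
   - F11 adds to 5 through a closed chair transition state (heat, or diphenyl phosphate as catalyst), again anti and with the same sense of chirality transfer; work-up gives 7.

3. Step 14. The hindered, doubly ortho-substituted carbene may be slow to form or may be diverted (azine formation, attack on ring E), and the stereocentres of ring D may oppose the facial preference of the catalyst, giving poor control at C3. The fallback sets out from 24 and comes back at 29; it gives up catalyst control for a classical ionic ring closure.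
   - Me3S+ I− and KOtBu (Corey–Chaykovsky epoxidation) give the diaryl oxirane F12.
   - ZnI2 (Meinwald rearrangement) gives the diarylacetaldehyde F13.
   - 4-Methoxyphenylmagnesium bromide gives the alcohol F14.
   - Aqueous TFA removes the 4-methoxybenzyl ether from the ring A oxygen, ionises the benzylic alcohol so that the phenol closes ring B trans, and hydrolyses the acetal.
   - C3 is not controlled in this sequence, so 29 would be separated by chromatography from its ring B (2S,3S) isomer F15.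

**Further compounds**

F1 | step 6 | 3,5-bis[(4-methoxyphenyl)methoxy]benzaldehyde | O=Cc1cc(OCc2ccc(OC)cc2)cc(OCc2ccc(OC)cc2)c1
F2 | step 6 | 2-bromo-3,5-bis[(4-methoxyphenyl)methoxy]benzaldehyde | O=Cc1cc(OCc2ccc(OC)cc2)cc(OCc2ccc(OC)cc2)c1Br
F3 | step 6 | 2-{2-bromo-3,5-bis[(4-methoxyphenyl)methoxy]phenyl}-1,3-dioxolane | Brc1c(C2OCCO2)cc(OCc2ccc(OC)cc2)cc1OCc1ccc(OC)cc1
F4 | step 6 | (3,5-dimethoxyphenyl){2-(1,3-dioxolan-2-yl)-4,6-bis[(4-methoxyphenyl)methoxy]phenyl}methanol (racemic) | OC(c1cc(OC)cc(OC)c1)c1c(C2OCCO2)cc(OCc2ccc(OC)cc2)cc1OCc1ccc(OC)cc1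
F5 | step 6 | (3,5-dimethoxyphenyl){2-(1,3-dioxolan-2-yl)-4,6-bis[(4-methoxyphenyl)methoxy]phenyl}methanone | O=C(c1cc(OC)cc(OC)c1)c1c(C2OCCO2)cc(OCc2ccc(OC)cc2)cc1OCc1ccc(OC)cc1
F6 | step 6 | hydrazone of ketone F5 | NN=C(c1cc(OC)cc(OC)c1)c1c(C2OCCO2)cc(OCc2ccc(OC)cc2)cc1OCc1ccc(OC)cc1
F7 | step 6 | diaryl diazomethane from F6 | [N-]=[N+]=C(c1cc(OC)cc(OC)c1)c1c(C2OCCO2)cc(OCc2ccc(OC)cc2)cc1OCc1ccc(OC)cc1
F8 | step 6 | 2-[(2S,3R)-3-(3,5-dimethoxyphenyl)-2-(4-methoxyphenyl)-6-[(4-methoxyphenyl)methoxy]-2,3-dihydro-1-benzofuran-4-yl]-1,3-dioxolane | O1CCOC1c1cc(OCc2ccc(OC)cc2)cc2c1[C@@H](c1cc(OC)cc(OC)c1)[C@@H](c1ccc(OC)cc1)O2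
F9 | step 6 | (2R,3R)-3-(3,5-dimethoxyphenyl)-6-hydroxy-2-(4-methoxyphenyl)-2,3-dihydro-1-benzofuran-4-carbaldehyde | O=Cc1cc(O)cc2c1[C@@H](c1cc(OC)cc(OC)c1)[C@H](c1ccc(OC)cc1)O2
F10 | step 3 | (1S)-4-[(tert-butyldimethylsilyl)oxy]-1-(3,5-dimethoxyphenyl)but-2-yn-1-yl methyl carbonate | CC(C)(C)[Si](C)(C)OCC#C[C@H](c1cc(OC)cc(OC)c1)OC(=O)OC
F11 | step 3 | 2-{(aS)-1-[(tert-butyldimethylsilyl)oxy]-4-(3,5-dimethoxyphenyl)buta-2,3-dien-2-yl}-4,4,5,5-tetramethyl-1,3,2-dioxaborolane | CC1(C)OB(OC1(C)C)C(CO[Si](C)(C)C(C)(C)C)=[C@]=C([H])c1cc(OC)cc(OC)c1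
F12 | step 14 | 2-{5-(1,3-dioxolan-2-yl)-2-[(4-methoxyphenyl)methoxy]phenyl}-2-[(2R,3R)-3-(3,5-dimethoxyphenyl)-6-ethoxy-2-(4-methoxyphenyl)-2,3-dihydro-1-benzofuran-4-yl]oxirane (both epimers) | C1OC1(c1cc(C2OCCO2)ccc1OCc1ccc(OC)cc1)c1cc(OCC)cc2c1[C@@H](c1cc(OC)cc(OC)c1)[C@H](c1ccc(OC)cc1)O2
F13 | step 14 | 2-{5-(1,3-dioxolan-2-yl)-2-[(4-methoxyphenyl)methoxy]phenyl}-2-[(2R,3R)-3-(3,5-dimethoxyphenyl)-6-ethoxy-2-(4-methoxyphenyl)-2,3-dihydro-1-benzofuran-4-yl]acetaldehyde (both epimers) | O=CC(c1cc(C2OCCO2)ccc1OCc1ccc(OC)cc1)c1cc(OCC)cc2c1[C@@H](c1cc(OC)cc(OC)c1)[C@H](c1ccc(OC)cc1)O2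
F14 | step 14 | 2-{5-(1,3-dioxolan-2-yl)-2-[(4-methoxyphenyl)methoxy]phenyl}-2-[(2R,3R)-3-(3,5-dimethoxyphenyl)-6-ethoxy-2-(4-methoxyphenyl)-2,3-dihydro-1-benzofuran-4-yl]-1-(4-methoxyphenyl)ethanol (mixture of isomers) | OC(c1ccc(OC)cc1)C(c1cc(C2OCCO2)ccc1OCc1ccc(OC)cc1)c1cc(OCC)cc2c1[C@@H](c1cc(OC)cc(OC)c1)[C@H](c1ccc(OC)cc1)O2
F15 | step 14 | (2S,3S)-3-[(2R,3R)-3-(3,5-dimethoxyphenyl)-6-ethoxy-2-(4-methoxyphenyl)-2,3-dihydro-1-benzofuran-4-yl]-2-(4-methoxyphenyl)-2,3-dihydro-1-benzofuran-5-carbaldehyde | O=Cc1ccc2c(c1)[C@H](c1cc(OCC)cc3c1[C@@H](c1cc(OC)cc(OC)c1)[C@H](c1ccc(OC)cc1)O3)[C@@H](c1ccc(OC)cc1)O2
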